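**Retrosynthetic overview**

- Target (1S,2S,3R): in ring B (C1–C2–C3–C4–C4a–C8a) C2 carries OH/COOH and C3 carries OH/CH2OH, with the two hydroxyls trans and the two carbon branches trans. This is the substituent pattern of an E-2,3-dioxybut-2-enedioate, so C1–C2 and C3–C4 are cut together as a [4+2].
- Diene: the E,E-hydroxy-o-quinodimethane photogenerated on ring A from a 2-benzylbenzaldehyde. Dienophile: dimethyl (E)-diacetoxyfumarate. A Ti(OiPr)4/TADDOL template sets endo mode and face. Ring B is the only ring formed; ring A and the pendant aryl ring are bought.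
- The aldehyde comes from a Suzuki–Miyaura coupling of the pinacol boronate of O-benzyl-6-bromovanillin with 3,4,5-tris(benzyloxy)benzyl bromide (from methyl gallate). Boron is chosen because a benzylic zinc reagent would add to the free aldehyde.
- After the cycloaddition: reduction of the C3 ester directed by the cis C4 hydroxyl, saponification of the acetates and the C2 ester, then one hydrogenolysis that removes four benzyl ethers and the benzylic C4 hydroxyl.

Key step: step 9

Assumption: the sense of induction of the titanium TADDOLate cannot be predicted for this new diene/dienophile pair; both enantiomers of the diol are equally available, and whichever proves to deliver the drawn adduct is taken.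

**Route**

Step 1
Reactants: 1 6-bromovanillin (2-bromo-4-hydroxy-5-methoxybenzaldehyde)
Product: 2 4-(benzyloxy)-2-bromo-5-methoxybenzaldehyde
Conditions: BnBr, K2CO3, DMF, rt
Reagents that add atoms: benzyl bromide, BrCc1ccccc1
Why: Williamson etherification: the phenoxide formed with K2CO3 displaces bromide from benzyl bromide, and the aldehyde and the aryl bromide are inert.

Step 2
Reactants: 2 4-(benzyloxy)-2-bromo-5-methoxybenzaldehyde
Product: 3 4-(benzyloxy)-5-methoxy-2-(4,4,5,5-tetramethyl-1,3,2-dioxaborolan-2-yl)benzaldehyde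
Conditions: B2pin2, PdCl2(dppf) (3 mol%), KOAc, 1,4-dioxane, 85 °C
Reagents that add atoms: bis(pinacolato)diboron, CC1(C)OB(OC1(C)C)B1OC(C)(C)C(C)(C)O1
Why: Miyaura borylation: oxidative addition of the aryl bromide to zerovalent palladium, acetate-assisted transmetalation with the diboron and reductive elimination; KOAc is too weak a base to start a Suzuki homocoupling and the aldehyde is tolerated.

Step 3
Reactants: 4 methyl gallate (methyl 3,4,5-trihydroxybenzoate)
Product: 5 methyl 3,4,5-tris(benzyloxy)benzoate
Conditions: BnBr (3.5 equiv), K2CO3, DMF, 60 °C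
Reagents that add atoms: benzyl bromide, BrCc1ccccc1
Why: Threefold Williamson etherification of the phenols; the methyl ester is not touched by K2CO3 in DMF.

Step 4
Reactants: 5 methyl 3,4,5-tris(benzyloxy)benzoate
Product: 6 [3,4,5-tris(benzyloxy)phenyl]methanol
Conditions: LiAlH4, THF, 0 °C to rt
Reagents that add atoms: none
Why: Hydride reduction of the benzoate ester to the benzylic alcohol; aryl benzyl ethers are stable to LiAlH4.

Step 5
Reactants: 6 [3,4,5-tris(benzyloxy)phenyl]methanol
Product: 7 3,4,5-tris(benzyloxy)benzyl bromide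
Conditions: PBr3, CH2Cl2, 0 °C
Reagents that add atoms: phosphorus tribromide, BrP(Br)Br
Why: Bromination of a primary benzylic alcohol through its phosphite ester and displacement by bromide; the bromide should be used promptly because it is an activated benzylic halide.

Step 6
Reactants: 3 4-(benzyloxy)-5-methoxy-2-(4,4,5,5-tetramethyl-1,3,2-dioxaborolan-2-yl)benzaldehyde; 7 3,4,5-tris(benzyloxy)benzyl bromide
Product: 8 4-(benzyloxy)-5-methoxy-2-[3,4,5-tris(benzyloxy)benzyl]benzaldehyde
Conditions: Pd(PPh3)4 (5 mol%), K2CO3, DME/H2O, 80 °C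
Reagents that add atoms: none
Why: Suzuki–Miyaura coupling between an arylboronate and a benzylic bromide: oxidative addition of the C–Br bond to zerovalent palladium, transmetalation of the aryl group and reductive elimination give the diarylmethane, and the boron reagent does not add to the free aldehyde.

Step 7
Reactants: 9 dihydroxyfumaric acid ((E)-2,3-dihydroxybut-2-enedioic acid)
Product: 10 dimethyl (E)-2,3-dihydroxybut-2-enedioate
Conditions: MeOH, dry HCl, 0 °C to rt, under argon
Reagents that add atoms: methanol, CO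
Why: Fischer esterification in cold acidic methanol, where the enediol neither decarboxylates nor is oxidized; the hydrogen-bonded E-enediol geometry is kept and the diester should crystallize from the medium.

Step 8
Reactants: 10 dimethyl (E)-2,3-dihydroxybut-2-enedioate
Product: 11 dimethyl (E)-2,3-diacetoxybut-2-enedioate
Conditions: Ac2O, pyridine, DMAP (cat.), CH2Cl2, 0 °C; recrystallization
Reagents that add atoms: acetic anhydride, CC(=O)OC(C)=O
Why: O-acylation of both enolic hydroxyls by DMAP-catalysed acyl transfer locks the E-enediol as its diacetate; the E isomer should be purified by crystallization and its geometry confirmed, since it is copied into C2 and C3.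

Step 9
Reactants: 8 4-(benzyloxy)-5-methoxy-2-[3,4,5-tris(benzyloxy)benzyl]benzaldehyde; 11 dimethyl (E)-2,3-diacetoxybut-2-enedioate
Product: 13 dimethyl (1S,2S,3S,4R)-2,3-diacetoxy-7-(benzyloxy)-4-hydroxy-6-methoxy-1-[3,4,5-tris(benzyloxy)phenyl]-1,2,3,4-tetrahydronaphthalene-2,3-dicarboxylate, via (E,E)-hydroxy-o-quinodimethane 12 (not isolated)
Conditions: Ti(OiPr)4 (2 equiv), TADDOL (2.2 equiv, as the single enantiomer that gives 13), 11 (3 equiv), degassed toluene, 4 Å MS, hν (365 nm LED), 0 °C to rt; then sat. aq. NaHCO3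
Reagents that add atoms: none
Why: Excitation (n to π*) of the aldehyde and 1,5-hydrogen transfer from the doubly benzylic CH2 give, after bond rotation, the long-lived E,E-dienol 12 (hydroxyl and aryl both outward), which is held as a titanium dienolate on the TADDOLate and adds to 11 in a concerted suprafacial [4+2] cycloaddition (photoenolization/Diels–Alder reaction). The closest known reactions are the titanium TADDOLate-controlled photoenolization/Diels–Alder reactions of 2-alkylbenzaldehydes with electron-poor alkenes, tetrasubstituted ones included, and the trapping of 2-benzylbenzaldehyde photoenols by fumarates; the diacetoxyfumarate is a new and more crowded member of that class, activated here by carbonyl coordination to titanium and by its two acyloxy groups. Ring B is closed by intermolecular cycloaddition, C1–C2 and C3–C4 forming together at the two exocyclic diene termini, which restores the aromaticity of ring A. C1 and C4 (aryl and hydroxyl cis) follow from the E,E geometry of 12, and C2 and C3 (trans acetoxy groups, trans esters) from the E geometry of 11, both transferred suprafacially. The step needs the endo mode in which the ester next to C4 lies under the diene (C3 ester cis to the C4 hydroxyl, C2 ester trans to the aryl group) and one diene face: the first is secured by the titanium bridge between the dienol oxygen and that ester carbonyl, the second by the aryl walls of the TADDOLate, and the twofold symmetry of 11 removes any regiochemical question.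

Step 10
Reactants: 13 dimethyl (1S,2S,3S,4R)-2,3-diacetoxy-7-(benzyloxy)-4-hydroxy-6-methoxy-1-[3,4,5-tris(benzyloxy)phenyl]-1,2,3,4-tetrahydronaphthalene-2,3-dicarboxylate
Product: 14 methyl (1S,2S,3S,4R)-2,3-diacetoxy-7-(benzyloxy)-4-hydroxy-3-(hydroxymethyl)-6-methoxy-1-[3,4,5-tris(benzyloxy)phenyl]-1,2,3,4-tetrahydronaphthalene-2-carboxylate
Conditions: BH3·SMe2 (3 equiv), NaBH4 (10 mol%), THF, 0 °C to rt; MeOH quench
Reagents that add atoms: none
Why: Saito-type hydroxyl-directed borane reduction: the C4 hydroxyl forms an alkoxyborane that coordinates and delivers hydride only to the cis C3 ester carbonyl through a six-membered chelate, whereas the C2 ester (trans to C4–O and shielded by the C1 aryl group and quaternary C3) and the acetates are not reduced by borane at this temperature; no stereocentre is formed or touched, and loss or migration of an acetate would be harmless because both are removed in step 11.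

Step 11
Reactants: 14 methyl (1S,2S,3S,4R)-2,3-diacetoxy-7-(benzyloxy)-4-hydroxy-3-(hydroxymethyl)-6-methoxy-1-[3,4,5-tris(benzyloxy)phenyl]-1,2,3,4-tetrahydronaphthalene-2-carboxylate
Product: 15 (1S,2S,3S,4R)-7-(benzyloxy)-2,3,4-trihydroxy-3-(hydroxymethyl)-6-methoxy-1-[3,4,5-tris(benzyloxy)phenyl]-1,2,3,4-tetrahydronaphthalene-2-carboxylic acid
Conditions: LiOH·H2O (8 equiv), THF/MeOH/H2O, rt to 45 °C; then 1 M HCl to pH 3 at 0 °C
Reagents that add atoms: lithium hydroxide, [Li+].[OH-]
Why: Ester saponification by acyl–oxygen cleavage removes the two tertiary acetates and the hindered C2 methyl ester (helped by the adjacent free hydroxyl); because C3 no longer bears a carbonyl group, no retro-aldol opening of the C3–C4 bond is possible, and the configuration is untouched.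

Step 12
Reactants: 15 (1S,2S,3S,4R)-7-(benzyloxy)-2,3,4-trihydroxy-3-(hydroxymethyl)-6-methoxy-1-[3,4,5-tris(benzyloxy)phenyl]-1,2,3,4-tetrahydronaphthalene-2-carboxylic acid
Product: 17 (1S,2S,3R)-2,3,7-trihydroxy-3-(hydroxymethyl)-6-methoxy-1-(3,4,5-trihydroxyphenyl)-1,2,3,4-tetrahydronaphthalene-2-carboxylic acid, via debenzylated 4-hydroxy acid 16 (not isolated)
Conditions: H2 (1–3 atm), 10% Pd/C, MeOH/AcOH (9:1), rt; filtration and evaporation under argon
Reagents that add atoms: none
Why: Heterogeneous hydrogenolysis: the four O-benzyl groups are cleaved first to give 16, whose C4 hydroxyl is then a p-hydroxybenzylic alcohol (para to the freed C7 phenol) that ionizes in AcOH to a quinone methide-like species and is reduced to CH2 on palladium; C1, C2 and C3 carry no benzylic C–O bond and keep their configuration (the C3 descriptor changes from S to R only through the priority change at C4).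

**Compound list**

1 | 6-bromovanillin (2-bromo-4-hydroxy-5-methoxybenzaldehyde) | COc1cc(C=O)c(Br)cc1O | starting material
2 | 4-(benzyloxy)-2-bromo-5-methoxybenzaldehyde | COc1cc(C=O)c(Br)cc1OCc1ccccc1 | intermediate
3 | 4-(benzyloxy)-5-methoxy-2-(4,4,5,5-tetramethyl-1,3,2-dioxaborolan-2-yl)benzaldehyde | COc1cc(C=O)c(cc1OCc1ccccc1)B1OC(C)(C)C(C)(C)O1 | intermediate
4 | methyl gallate (methyl 3,4,5-trihydroxybenzoate) | COC(=O)c1cc(O)c(O)c(O)c1 | starting material
5 | methyl 3,4,5-tris(benzyloxy)benzoate | COC(=O)c1cc(OCc2ccccc2)c(OCc2ccccc2)c(OCc2ccccc2)c1 | intermediate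
6 | [3,4,5-tris(benzyloxy)phenyl]methanol | OCc1cc(OCc2ccccc2)c(OCc2ccccc2)c(OCc2ccccc2)c1 | intermediate
7 | 3,4,5-tris(benzyloxy)benzyl bromide | BrCc1cc(OCc2ccccc2)c(OCc2ccccc2)c(OCc2ccccc2)c1 | intermediate
8 | 4-(benzyloxy)-5-methoxy-2-[3,4,5-tris(benzyloxy)benzyl]benzaldehyde | COc1cc(C=O)c(cc1OCc1ccccc1)Cc1cc(OCc2ccccc2)c(OCc2ccccc2)c(OCc2ccccc2)c1 | intermediate
9 | dihydroxyfumaric acid ((E)-2,3-dihydroxybut-2-enedioic acid) | OC(=O)/C(O)=C(O)/C(=O)O | starting material
10 | dimethyl (E)-2,3-dihydroxybut-2-enedioate | COC(=O)/C(O)=C(O)/C(=O)OC | intermediate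
11 | dimethyl (E)-2,3-diacetoxybut-2-enedioate | COC(=O)/C(OC(C)=O)=C(OC(C)=O)/C(=O)OC | intermediate
12 | (E,E)-hydroxy-o-quinodimethane of 8: 3-(benzyloxy)-6-[(E)-hydroxymethylidene]-2-methoxy-5-[(E)-3,4,5-tris(benzyloxy)benzylidene]cyclohexa-1,3-diene, present as its titanium alkoxide | O/C=C1\C=C(OC)C(OCc2ccccc2)=C/C1=C\c3cc(OCc2ccccc2)c(OCc2ccccc2)c(OCc2ccccc2)c3 | intermediate (not isolated)
13 | dimethyl (1S,2S,3S,4R)-2,3-diacetoxy-7-(benzyloxy)-4-hydroxy-6-methoxy-1-[3,4,5-tris(benzyloxy)phenyl]-1,2,3,4-tetrahydronaphthalene-2,3-dicarboxylate | COc1cc2c(cc1OCc1ccccc1)[C@H](c1cc(OCc3ccccc3)c(OCc3ccccc3)c(OCc3ccccc3)c1)[C@@](OC(C)=O)(C(=O)OC)[C@](OC(C)=O)(C(=O)OC)[C@@H]2O | intermediate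
14 | methyl (1S,2S,3S,4R)-2,3-diacetoxy-7-(benzyloxy)-4-hydroxy-3-(hydroxymethyl)-6-methoxy-1-[3,4,5-tris(benzyloxy)phenyl]-1,2,3,4-tetrahydronaphthalene-2-carboxylate | COc1cc2c(cc1OCc1ccccc1)[C@H](c1cc(OCc3ccccc3)c(OCc3ccccc3)c(OCc3ccccc3)c1)[C@@](OC(C)=O)(C(=O)OC)[C@](OC(C)=O)(CO)[C@@H]2O | intermediate
15 | (1S,2S,3S,4R)-7-(benzyloxy)-2,3,4-trihydroxy-3-(hydroxymethyl)-6-methoxy-1-[3,4,5-tris(benzyloxy)phenyl]-1,2,3,4-tetrahydronaphthalene-2-carboxylic acid | COc1cc2c(cc1OCc1ccccc1)[C@H](c1cc(OCc3ccccc3)c(OCc3ccccc3)c(OCc3ccccc3)c1)[C@@](O)(C(=O)O)[C@](O)(CO)[C@@H]2O | intermediate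
16 | (1S,2S,3S,4R)-2,3,4,7-tetrahydroxy-3-(hydroxymethyl)-6-methoxy-1-(3,4,5-trihydroxyphenyl)-1,2,3,4-tetrahydronaphthalene-2-carboxylic acid | COc1cc2c(cc1O)[C@H](c1cc(O)c(O)c(O)c1)[C@@](O)(C(=O)O)[C@](O)(CO)[C@@H]2O | intermediate (not isolated)
17 | (1S,2S,3R)-2,3,7-trihydroxy-3-(hydroxymethyl)-6-methoxy-1-(3,4,5-trihydroxyphenyl)-1,2,3,4-tetrahydronaphthalene-2-carboxylic acid | COc1cc2c(cc1O)[C@H](c1cc(O)c(O)c(O)c1)[C@@](O)(C(=O)O)[C@](O)(CO)C2 | target

**Totals**

Total step count: 12. Longest linear sequence: 8 steps (4 → 5 → 6 → 7 → 8 → 13 → 14 → 15 → 17).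

**Steps most likely to fail**

1. Step 9. The titanium-bound dienol is short-lived and the dienophile is acyclic, tetrasubstituted and crowded. Capture may be slower than reversion of the dienol to the aldehyde or its photodecay, and acetyl transfer from the enol acetate to titanium alkoxide or loss of endo and facial control may intervene. Fallback: separate the photochemistry from the cycloaddition. Setting out from 8, irradiation (365 nm) in benzene saturated with SO2 should trap the E,E-dienol by cheletropic addition as the cis hydroxy sulfone, racemic cis-5-(benzyloxy)-1-hydroxy-6-methoxy-3-[3,4,5-tris(benzyloxy)phenyl]-1,3-dihydrobenzo[c]thiophene 2,2-dioxide F1, a known way of storing the photoenols of 2-benzylbenzaldehydes. Warming F1 with excess 11 and the same Ti(OiPr)4/TADDOL template in toluene at 40–60 °C would extrude SO2 and regenerate the same titanium dienolate thermally and continuously. The dienophile can then be used at high concentration and for long times without competing photochemistry. The fallback comes back to the route at 13.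

2. Step 10. Hydride delivery may not be selective (reduction of the C2 ester or of the acetates, acetyl migration), or the neopentyl-type C3 ester may resist reduction. Fallback: differentiate the two esters through the C4 cation. Setting out from 13, TFA in CH2Cl2 at 0 °C should ionize the p-alkoxybenzylic C4 hydroxyl. The C2 ester carbonyl, which sits 1,3 to C4 on the face opposite to the departing hydroxyl, should capture the cation with loss of the methyl group. This would give the bridged C2→C4 γ-lactone, methyl (1S,2S,3S,4S)-2,3-diacetoxy-7-(benzyloxy)-6-methoxy-1-[3,4,5-tris(benzyloxy)phenyl]-1,2,3,4-tetrahydronaphthalene-3-carboxylate 2,4-carbolactone F2. C3 has no hydrogen and no free hydroxyl, so neither elimination nor pinacol-type shift competes. F2 is in effect a benzylic ester of the C2 acid. H2 with Pd/C in EtOAc/MeOH should therefore cleave the C4–O bond together with the four benzyl ethers, giving (1S,2S,3S)-2,3-diacetoxy-7-hydroxy-6-methoxy-3-(methoxycarbonyl)-1-(3,4,5-trihydroxyphenyl)-1,2,3,4-tetrahydronaphthalene-2-carboxylic acid F3. Excess LiBH4 in THF/MeOH, followed by acidic methanol work-up, should reduce the C3 methyl ester and remove the acetates while the carboxylate is left. The fallback comes back to the route at 17.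

3. Step 12. Hydrogenolysis of the C4–O bond may stall after debenzylation (halting at 16), and long exposure invites air oxidation of the pyrogallol ring. Fallback: remove the C4 oxygen by a radical path before deprotection. Setting out from 14, 1,1'-thiocarbonyldiimidazole and DMAP in toluene at 80 °C should tie the cis C4 hydroxyl and the C3 hydroxymethyl group into the six-membered cyclic thionocarbonate of 14, F4. Bu3SnH and AIBN in toluene at 110 °C should then cleave the ring regioselectively at the benzylic C4–O bond (Barton-type deoxygenation of a cyclic thionocarbonate), leaving methyl (1S,2S,3R)-2,3-diacetoxy-7-(benzyloxy)-6-methoxy-3-{[(tributylstannylsulfanyl)carbonyloxy]methyl}-1-[3,4,5-tris(benzyloxy)phenyl]-1,2,3,4-tetrahydronaphthalene-2-carboxylate F5. LiOH in THF/MeOH/H2O would remove the thiocarbonate, the acetates and the methyl ester to give (1S,2S,3R)-7-(benzyloxy)-2,3-dihydroxy-3-(hydroxymethyl)-6-methoxy-1-[3,4,5-tris(benzyloxy)phenyl]-1,2,3,4-tetrahydronaphthalene-2-carboxylic acid F6. H2 with Pd/C then only has to cleave benzyl ethers. The fallback comes back to the route at 17.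

**Further compounds**

F1 | step 9 | cis-5-(benzyloxy)-1-hydroxy-6-methoxy-3-[3,4,5-tris(benzyloxy)phenyl]-1,3-dihydrobenzo[c]thiophene 2,2-dioxide (racemic, one enantiomer drawn) | COc1cc2c(cc1OCc1ccccc1)[C@H](c1cc(OCc3ccccc3)c(OCc3ccccc3)c(OCc3ccccc3)c1)S(=O)(=O)[C@@H]2O
F2 | step 10 | methyl (1S,2S,3S,4S)-2,3-diacetoxy-7-(benzyloxy)-6-methoxy-1-[3,4,5-tris(benzyloxy)phenyl]-1,2,3,4-tetrahydronaphthalene-3-carboxylate 2,4-carbolactone | COc1cc2c(cc1OCc1ccccc1)[C@H](c1cc(OCc3ccccc3)c(OCc3ccccc3)c(OCc3ccccc3)c1)[C@@](OC(C)=O)(C(=O)O4)[C@](OC(C)=O)(C(=O)OC)[C@H]24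
F3 | step 10 | (1S,2S,3S)-2,3-diacetoxy-7-hydroxy-6-methoxy-3-(methoxycarbonyl)-1-(3,4,5-trihydroxyphenyl)-1,2,3,4-tetrahydronaphthalene-2-carboxylic acid | COc1cc2c(cc1O)[C@H](c1cc(O)c(O)c(O)c1)[C@@](OC(C)=O)(C(=O)O)[C@](OC(C)=O)(C(=O)OC)C2
F4 | step 12 | cyclic thionocarbonate of 14 (C4–O–C(=S)–O–CH2–C3, six-membered, cis-fused; 1S,2S,3S,4R) | COc1cc2c(cc1OCc1ccccc1)[C@H](c1cc(OCc3ccccc3)c(OCc3ccccc3)c(OCc3ccccc3)c1)[C@@](OC(C)=O)(C(=O)OC)[C@](OC(C)=O)(CO4)[C@@H]2OC4=S
F5 | step 12 | methyl (1S,2S,3R)-2,3-diacetoxy-7-(benzyloxy)-6-methoxy-3-{[(tributylstannylsulfanyl)carbonyloxy]methyl}-1-[3,4,5-tris(benzyloxy)phenyl]-1,2,3,4-tetrahydronaphthalene-2-carboxylate | COc1cc2c(cc1OCc1ccccc1)[C@H](c1cc(OCc3ccccc3)c(OCc3ccccc3)c(OCc3ccccc3)c1)[C@@](OC(C)=O)(C(=O)OC)[C@](OC(C)=O)(COC(=O)S[Sn](CCCC)(CCCC)CCCC)C2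
F6 | step 12 | (1S,2S,3R)-7-(benzyloxy)-2,3-dihydroxy-3-(hydroxymethyl)-6-methoxy-1-[3,4,5-tris(benzyloxy)phenyl]-1,2,3,4-tetrahydronaphthalene-2-carboxylic acid | COc1cc2c(cc1OCc1ccccc1)[C@H](c1cc(OCc3ccccc3)c(OCc3ccccc3)c(OCc3ccccc3)c1)[C@@](O)(C(=O)O)[C@](O)(CO)C2
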